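Watch one quotient while you repeat this exchange, in which Q takes the place of X on the complex J in two steps, through E to L.

| flask | J | Q | remark | time |
|---|---|---|---|---|
| south | 1.5 M | 1.35 M | one stirred flow tank at steady state, fed with the mixture as stated, mean residence time 80 s |  |
| north-east | 1.5 M | 1.35 M | a closed flask charged with all of it at once and left for 80 s | 80 s |
| south-west | 1.5 M | 1.35 M (fed, over 64.0 s) | all but Q at the start; Q goes in evenly over 64.0 s, the run ends at 80 s | 80 s |
| east | 1.5 M (fed, over 64.0 s) | 1.35 M | a stirred flask in which J is dosed at a steady rate over 64.0 s without added volume, worked up at 80 s | 80 s |

    J + Q ⇌ X + E (K1 = 0.13, k1 = 0.051 M⁻¹ s⁻¹)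
    E + Q ⇌ X + L (K2 = 0.18, k2 = 0.20 M⁻¹ s⁻¹)

- the stated concentrations are those of everything mixed, before any reaction; amounts are the same in each set-up
- the feed brings no volume worth counting
- run time (north-east): 80 s

1. the set-up with the highest amount of E at the outlet or at the end, in percent of the J put in ("none" if the first two lie within 2 percentage points) (south / north-east / south-west / east / none)
2. amount of E at the outlet or at the end, in percent of the J put in, south
3. amount of E at the outlet or at the end, in percent of the J put in, north-east
4. amount of E at the outlet or at the end, in percent of the J put in, south-west
5. amount of E at the outlet or at the end, in percent of the J put in, east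

**The quotient.** I subtract the first step from the second, so that Q and X cancel and two E go to J plus L, a disproportionation; once both steps stand in balance, D, the concentration of J times that of L over the square of that of E, equals the second constant over the first, 1.38.

**Fast rung.** At Q as charged, with the way back not counted, E has a forward half-life of 2.57 s and J one of 10.1 s, so a given E reacts on sooner than a given J reacts; these are times per molecule, and they do not compare the rates at which E forms and goes on.

**Slow rung.** The hold after dosing, 16.0 s, is longer than the half-life of J, and the north-east flask has 7.95 such half-lives, so I expect balance in the north-east, south-west and east flasks. Part of the south tank's contents leaves early, so I expect it a little lower.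

**Two rounds.** Round one ignores L and takes J and Q as equal at their geometric mean, so that the ratio of E to remaining J is the root of the first constant, 0.361; this gives E 0.377 M and leaves J 1.12 M. Round two puts that back: J stays, E and L share the 0.377 M, and solving D for the share gives E 0.280 M, which is 18.7 % of the J put in.

**The forecast.** It gives 17.8 % south, 18.5 % north-east, 18.5 % south-west and 18.5 % east, so best is none, and it says: “The flask is therefore fully equilibrated by 80 s.” Its north-east figure lies slightly below mine.

**The outcome.** The simulation gives 17.8 % south, 18.5 % north-east, 18.5 % south-west and 18.5 % east, so best is none. In the east flask the readings of J, L and E give a quotient of 1.38 against D of 1.38, while in the south tank they give 1.48, higher than D. E stays low because X and E fall back to J and Q: with that return struck out, the north-east flask holds 77.1 % of E instead of 18.5 %.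

The numbers of this flask belong to no real substance, and the outcome is calculated.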